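Everything rests on cutting the C2–O bond of ring B, the benzoic acid ring, so that its C2 phenol is made last. The key step lets the C1 carboxylate of ring B steer palladium to C2–H, the single hydrogen-bearing carbon ortho to the carboxyl because C6 holds the propyl group, lying between C1 and the C3 oxygen that carries the ring A aroyl group; dioxygen then turns this C–H into C–OH in one operation. The precursor is a catechol-derived depside acid, 4-(benzyloxy)-5-[(2,4-dimethoxy-6-propylbenzoyl)oxy]-2-propylbenzoic acid, whose two oxygens are told apart at the aldehyde stage. Hydrogenolysis of the benzyl ether should then give the target.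

Key step: step 9

Remark: ring A is the 2,4-dimethoxy-6-propylbenzoyl ring; ring B is numbered as in the target (C1 carboxyl, C2 and C4 hydroxyl, C3 aroyloxy, C6 propyl), so the carbon called C2 here is C6 in the locants of the precursor acid.

Step 1
Reactants: 1 1-bromo-3,5-dimethoxybenzene
Product: 2 1,3-dimethoxy-5-propylbenzene
Conditions: n-PrMgBr (1.3 equiv), NiCl2(dppp) (2 mol %), THF, 0 °C to reflux
Reagents that add atoms: n-propylmagnesium bromide, CCC[Mg]Br
Why: Kumada–Corriu cross-coupling, in which the aryl bromide adds to zerovalent nickel, the primary Grignard reagent transmetalates and reductive elimination forms the aryl–propyl bond, the chelating dppp ligand holding back β-hydride elimination and isomerisation of the propyl group.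

Step 2
Reactants: 2 1,3-dimethoxy-5-propylbenzene
Product: 4 2,4-dimethoxy-6-propylbenzaldehyde, via iminium chloride 3 (not isolated)
Conditions: POCl3 (1.5 equiv), DMF, 0 °C to 70 °C; then H2O
Reagents that add atoms: N,N-dimethylformamide, CN(C)C=O; water, O
Why: Vilsmeier–Haack formylation, in which the chloroiminium ion attacks the ring carbon para to one methoxy group and next to propyl, the usual site for 5-alkylresorcinol dimethyl ethers because the carbon between the two methoxy groups is more crowded, and water hydrolyses the iminium salt.

Step 3
Reactants: 4 2,4-dimethoxy-6-propylbenzaldehyde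
Product: 5 2,4-dimethoxy-6-propylbenzoic acid
Conditions: NaClO2, NaH2PO4, 2-methylbut-2-ene, t-BuOH/H2O, rt
Reagents that add atoms: sodium chlorite, [Na+].[O-]Cl=O
Why: Pinnick oxidation, in which chlorous acid adds to the aldehyde and fragments to the acid while 2-methylbut-2-ene traps the hypochlorous acid that could otherwise chlorinate the electron-rich ring.

Step 4
Reactants: 6 1,2-dimethoxy-4-propylbenzene
Product: 8 4,5-dimethoxy-2-propylbenzaldehyde, via α-chloro ether 7 (not isolated)
Conditions: Cl2CHOMe (1.2 equiv), TiCl4 (2 equiv), CH2Cl2, 0 °C; then H2O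
Reagents that add atoms: dichloromethyl methyl ether, COC(Cl)Cl; water, O
Why: Rieche formylation, in which the TiCl4-activated dichloromethyl ether substitutes the only free ring carbon para to a methoxy group (ortho to propyl), as 4-alkylveratroles generally react, and the chloro ether hydrolyses on work-up.

Step 5
Reactants: 8 4,5-dimethoxy-2-propylbenzaldehyde
Product: 10 4,5-dihydroxy-2-propylbenzaldehyde, via cyclic bromoborane 9 (not isolated)
Conditions: BBr3 (3 equiv), CH2Cl2, −78 °C to rt; then H2O
Reagents that add atoms: none
Why: Lewis acid cleavage of aryl methyl ethers, in which BBr3 coordinates each methoxy oxygen and bromide removes the methyl group by SN2 attack, the catechol borate being hydrolysed on work-up and the aldehyde recovered unchanged.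

Step 6
Reactants: 10 4,5-dihydroxy-2-propylbenzaldehyde
Product: 11 4-(benzyloxy)-5-hydroxy-2-propylbenzaldehyde
Conditions: BnBr (1.05 equiv), NaHCO3 (1.5 equiv), NaI (cat.), DMF, 40 °C
Reagents that add atoms: benzyl bromide, BrCc1ccccc1
Why: Regioselective Williamson etherification, in which the weak base ionises only the hydroxyl para to the formyl group, the more acidic of the two, so one equivalent of benzyl bromide alkylates that oxygen, as is well established for 3,4-dihydroxybenzaldehyde.

Step 7
Reactants: 5 2,4-dimethoxy-6-propylbenzoic acid; 11 4-(benzyloxy)-5-hydroxy-2-propylbenzaldehyde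
Product: 13 2-(benzyloxy)-5-formyl-4-propylphenyl 2,4-dimethoxy-6-propylbenzoate, via acid chloride 12 (not isolated)
Conditions: 5, (COCl)2, DMF (cat.), CH2Cl2, rt, volatiles removed; then 11, Et3N, DMAP (cat.), CH2Cl2, 0 °C to rt
Reagents that add atoms: none
Why: Acyl chloride formation followed by DMAP-catalysed acylation of the remaining phenol (nucleophilic acyl substitution), the acyl chloride being chosen because the acid carries two ortho substituents and needs strong activation.

Step 8
Reactants: 13 2-(benzyloxy)-5-formyl-4-propylphenyl 2,4-dimethoxy-6-propylbenzoate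
Product: 14 4-(benzyloxy)-5-[(2,4-dimethoxy-6-propylbenzoyl)oxy]-2-propylbenzoic acid
Conditions: NaClO2, NaH2PO4, 2-methylbut-2-ene, t-BuOH/THF/H2O, 0 °C to rt
Reagents that add atoms: sodium chlorite, [Na+].[O-]Cl=O
Why: Pinnick oxidation under buffered, weakly acidic conditions that leave the hindered aryl ester and the benzyl ether untouched, with 2-methylbut-2-ene scavenging hypochlorous acid so that neither electron-rich ring is chlorinated.

Step 9
Reactants: 14 4-(benzyloxy)-5-[(2,4-dimethoxy-6-propylbenzoyl)oxy]-2-propylbenzoic acid
Product: 15 4-(benzyloxy)-3-[(2,4-dimethoxy-6-propylbenzoyl)oxy]-2-hydroxy-6-propylbenzoic acid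
Conditions: Pd(OAc)2 (10 mol %), KOAc (2 equiv), 1,4-benzoquinone (1 equiv), O2 (1 atm), DMA, 115 °C; then dilute HCl
Reagents that add atoms: dioxygen, O=O
Why: The potassium carboxylate of 14 binds divalent palladium, and concerted metalation–deprotonation with acetate as internal base cleaves the only ortho C–H bond (C6 of 14, the future C2) to give a five-membered palladacycle; dioxygen, assisted by benzoquinone, then oxygenates the aryl–palladium bond and protonolysis releases the salicylic acid and divalent palladium. The closest known reaction type is the carboxylate-directed ortho C–H hydroxylation of potassium benzoates with Pd(OAc)2 under O2, which is known for ortho-alkyl benzoic acids as well. No ring is closed and no stereocenter is formed. The step needs site selectivity for this aryl C–H bond over the benzylic C–H bonds of both propyl groups and of the benzyl ether and over the C–H bonds of ring A; the substrate secures it because the carboxylate can form the five-membered palladacycle only at its own ortho carbons, one of which carries propyl, and ring A has no free carboxyl. The neighbouring aroyloxy oxygen raises the acidity of the reacting C–H bond, which should help the deprotonative metalation, and the ring A ester should resist acetate at 115 °C because its carbonyl is flanked by methoxy and propyl groups.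

Step 10
Reactants: 15 4-(benzyloxy)-3-[(2,4-dimethoxy-6-propylbenzoyl)oxy]-2-hydroxy-6-propylbenzoic acid
Product: 16 3-[(2,4-dimethoxy-6-propylbenzoyl)oxy]-2,4-dihydroxy-6-propylbenzoic acid
Conditions: H2 (1 atm), 10% Pd/C, EtOAc, rt
Reagents that add atoms: none
Why: Hydrogenolysis of the benzyl aryl ether gives toluene and the free C4 phenol, and the neutral conditions at room temperature should leave the depside ester in place and avoid decarboxylation of the 2,4-dihydroxybenzoic acid.

Compound list
1 | 1-bromo-3,5-dimethoxybenzene | COc1cc(Br)cc(OC)c1 | starting material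
2 | 1,3-dimethoxy-5-propylbenzene | CCCc1cc(OC)cc(OC)c1 | intermediate
3 | N-[(2,4-dimethoxy-6-propylphenyl)methylidene]-N-methylmethanaminium chloride (iminium chloride) | CCCc1cc(OC)cc(OC)c1C=[N+](C)C.[Cl-] | intermediate
4 | 2,4-dimethoxy-6-propylbenzaldehyde | CCCc1cc(OC)cc(OC)c1C=O | intermediate
5 | 2,4-dimethoxy-6-propylbenzoic acid | CCCc1cc(OC)cc(OC)c1C(=O)O | intermediate
6 | 1,2-dimethoxy-4-propylbenzene | CCCc1ccc(OC)c(OC)c1 | starting material
7 | 1-[chloro(methoxy)methyl]-4,5-dimethoxy-2-propylbenzene (α-chloro ether, racemic) | CCCc1cc(OC)c(OC)cc1C(Cl)OC | intermediate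
8 | 4,5-dimethoxy-2-propylbenzaldehyde | CCCc1cc(OC)c(OC)cc1C=O | intermediate
9 | 2-bromo-6-propyl-1,3,2-benzodioxaborole-5-carbaldehyde (cyclic bromoborane) | CCCc1cc2OB(Br)Oc2cc1C=O | intermediate
10 | 4,5-dihydroxy-2-propylbenzaldehyde | CCCc1cc(O)c(O)cc1C=O | intermediate
11 | 4-(benzyloxy)-5-hydroxy-2-propylbenzaldehyde | CCCc1cc(OCc2ccccc2)c(O)cc1C=O | intermediate
12 | 2,4-dimethoxy-6-propylbenzoyl chloride (acid chloride) | CCCc1cc(OC)cc(OC)c1C(=O)Cl | intermediate
13 | 2-(benzyloxy)-5-formyl-4-propylphenyl 2,4-dimethoxy-6-propylbenzoate | CCCc1cc(OC)cc(OC)c1C(=O)Oc1cc(C=O)c(CCC)cc1OCc1ccccc1 | intermediate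
14 | 4-(benzyloxy)-5-[(2,4-dimethoxy-6-propylbenzoyl)oxy]-2-propylbenzoic acid | CCCc1cc(OC)cc(OC)c1C(=O)Oc1cc(C(=O)O)c(CCC)cc1OCc1ccccc1 | intermediate
15 | 4-(benzyloxy)-3-[(2,4-dimethoxy-6-propylbenzoyl)oxy]-2-hydroxy-6-propylbenzoic acid | CCCc1cc(OC)cc(OC)c1C(=O)Oc1c(O)c(C(=O)O)c(CCC)cc1OCc1ccccc1 | intermediate
16 | 3-[(2,4-dimethoxy-6-propylbenzoyl)oxy]-2,4-dihydroxy-6-propylbenzoic acid | CCCc1cc(OC)cc(OC)c1C(=O)Oc1c(O)cc(CCC)c(C(=O)O)c1O | target

Total step count: 10. Longest linear sequence: 7 steps (6 to 16 through steps 4–10; the ring A branch through steps 1–3 and 7–10 is equally long).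

Steps most likely to fail

Step 9. Palladation at the crowded ortho carbon beside the aroyloxy group may be slow. At 115 °C the electron-rich, doubly ortho-substituted salicylate that forms may also lose CO2 under palladium catalysis, or pass its aroyl group from O3 to the new O2 phenoxide. The fallback installs the oxygen before the acylation and sets out from 11. Bromination with NBS in MeCN at 0 °C should enter ortho to the free hydroxyl, between OH and CHO, giving 4-(benzyloxy)-2-bromo-3-hydroxy-6-propylbenzaldehyde F1. Copper-mediated hydrolysis of the aryl bromide (aqueous NaOH, copper powder, reflux) should give 4-(benzyloxy)-2,3-dihydroxy-6-propylbenzaldehyde F2. Its disodium salt (NaH, 2 equiv, THF–DMF, 0 °C) is acylated with one equivalent of acid chloride 12. The acyl group should settle on O3 because the O2 phenoxide is conjugated with and chelated to the formyl group, giving 6-(benzyloxy)-3-formyl-2-hydroxy-4-propylphenyl 2,4-dimethoxy-6-propylbenzoate F3. Pinnick oxidation (NaClO2, NaH2PO4, 2-methylbut-2-ene) then gives 15, where the route is rejoined before step 10.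

Step 6. Over-alkylation to the bis(benzyl) ether, or alkylation at the wrong oxygen, may occur if the two phenols are not ionised selectively. The fallback caps both oxygens first and sets out from 10. Ac2O in pyridine should give 4-formyl-5-propyl-1,2-phenylene diacetate F4. On heating with BnBr, K2CO3 and KI in acetone, the acetate para to the formyl group, the more labile one, should be exchanged for benzyl while the other oxygen stays capped, giving 2-(benzyloxy)-5-formyl-4-propylphenyl acetate F5. K2CO3 in MeOH at rt removes the remaining acetate and returns the route at 11.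

Step 2. Formylation may occur partly at the carbon between the two methoxy groups, giving an aldehyde isomer that is hard to remove, or the conversion may stay incomplete. The fallback replaces formylation–oxidation by halogenation–carboxylation and sets out from 2. NBS in MeCN at 0 °C should brominate para to a methoxy group and next to propyl, giving 2-bromo-1,5-dimethoxy-3-propylbenzene F6. Bromine–lithium exchange (n-BuLi, THF, −78 °C), quenching with CO2 and acidic work-up should give acid 5 directly, so that 4 and step 3 are bypassed.

Further compounds
F1 | step 9 | 4-(benzyloxy)-2-bromo-3-hydroxy-6-propylbenzaldehyde | CCCc1cc(OCc2ccccc2)c(O)c(Br)c1C=O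
F2 | step 9 | 4-(benzyloxy)-2,3-dihydroxy-6-propylbenzaldehyde | CCCc1cc(OCc2ccccc2)c(O)c(O)c1C=O
F3 | step 9 | 6-(benzyloxy)-3-formyl-2-hydroxy-4-propylphenyl 2,4-dimethoxy-6-propylbenzoate | CCCc1cc(OC)cc(OC)c1C(=O)Oc1c(O)c(C=O)c(CCC)cc1OCc1ccccc1
F4 | step 6 | 4-formyl-5-propyl-1,2-phenylene diacetate | CCCc1cc(OC(C)=O)c(OC(C)=O)cc1C=O
F5 | step 6 | 2-(benzyloxy)-5-formyl-4-propylphenyl acetate | CCCc1cc(OCc2ccccc2)c(OC(C)=O)cc1C=O
F6 | step 2 | 2-bromo-1,5-dimethoxy-3-propylbenzene | CCCc1cc(OC)cc(OC)c1Br
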